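## The problem

The target is a 19-membered cyclophane of four benzene rings: ring A (a catechol with an aryloxy group beside it), an ether oxygen, ring B (para-phenylene), a CH2CH2 bridge, ring C (substituted like ring A), a second ether oxygen, ring D (meta-phenylene) and a second CH2CH2 bridge back to ring A. It has no stereocentre, so the task is one of connectivity: two diaryl ether bonds, two aryl–CH2CH2–aryl bridges and one macrocyclisation that must outrun oligomerisation. Rings A and C share the 1-alkyl-3,4-dihydroxy-5-aryloxy pattern, so one building block can serve for both. The two catechols are easily oxidised to ortho-quinones and bind metals, so they should stay as methyl ethers until the last step. The diaryl ethers then have to survive the Lewis acid that frees them. Any aldehyde kept for ring closure must be masked while an organolithium is in the flask. The feature that opens the key step is the bridge between C4 of ring B and C1 of ring C: each bridge carbon carries one aryl group and nothing else. The bridge therefore maps onto a vinyl group whose boron-bound carbon receives ring B from boron and whose terminal carbon receives ring C from palladium. The cost is a boron atom on one bridge carbon, a stereocentre with no counterpart in the target, which is replaced by hydrogen directly afterwards.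

## Retrosynthesis

The four O–CH3 bonds of the target 19 are cut first, giving the macrocyclic tetramethyl ether 18. Methyl ethers are chosen over benzyl ethers because they survive organolithium, palladium, low-valent titanium and hydrogenation. The forward step must cleave four alkyl aryl ethers while leaving two diaryl ethers intact, which a boron trihalide does.

The central C–C bond of the bridge between rings A and D is cut next, as the alkene of stilbene 17, which leads to the open dialdehyde 16. The neighbouring cuts would close the ring at an ether oxygen or at the B–C bridge. The A–D cut is preferred because both ends are then benzaldehydes, the oxidation level at which rings A and D are bought. It also leaves both ethers and the B–C bridge to be made intermolecularly, where concentration helps. The forward reaction is a reductive carbonyl coupling at high dilution followed by hydrogenation.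

Dialdehyde 16 is traced to the bis(dioxolane) 15, and 15 to the benzylic pinacol boronate 14 by replacing one bridge C–H by C–B. This adds a boron atom in the retrosynthetic direction and is justified only by the next cut. The forward steps are a fluoride-promoted protodeboronation, which is easy at a benzylic carbon, and an acetal hydrolysis.

In 14 both aryl–carbon bonds of the B–C bridge are cut at once, giving the ring A–O–ring B boronate 5, vinyllithium 12 and the ring C–O–ring D triflate 10. The alternatives for this bridge (olefination then hydrogenation, or alkyne coupling then hydrogenation) would put a third and fourth aldehyde-level carbon into a molecule that already has two masked aldehydes. Here the bridge carbons come from 12, and rings B and C need only a boron and a triflate, which are orthogonal to the acetals. The precursors are two fragments of similar size and a two-carbon linchpin. The forward reaction must make the 1,2-shift of ring B faster than direct aryl transfer from boron to palladium.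

Boronate 5 is cut at the C–B bond to bromide 4, at the acetal to aldehyde 3, and at the ring B C–O bond to 3-hydroxy-4,5-dimethoxybenzaldehyde 1 and (4-bromophenyl)boronic acid 2. An oxidative copper coupling at room temperature is chosen for the ether because it leaves the aryl bromide untouched for the later borylation.

Triflate 10 is cut at the O–S bond to phenol 9. The phenol oxygen of 9 is traced to the formyl group of aldehyde 7 through an aryl formate. The ring D C–O bond of 7 is then cut to the same phenol 1 and 2-(3-bromophenyl)-1,3-dioxolane 6. Using 1 for ring C as well as ring A means that both halves start from one purchased compound. Ring D arrives with its aldehyde already masked, so the two carbonyl groups of this fragment never have to be told apart. The unhindered partner 6 takes the role of the halide and the hindered one that of the phenol, which is the better arrangement for a copper-catalysed etherification.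

Vinyllithium 12 is traced to tetravinyltin 11 by tin–lithium exchange, which gives the halide-free reagent that the key step needs.

## Roads not taken

Alternative 1: The cut runs through ring C itself. Two ring bonds are disconnected so that the ring is assembled from 4-chloro-2,3-diisopropoxycyclobut-2-en-1-one A2 and the alkenylstannane tributyl[4-(4-benzyloxyphenyl)but-1-en-2-yl]stannane A3. In the forward direction a palladium-catalysed Stille coupling joins C4 of A2 to the tin-bearing carbon of A3. Warming opens the four-membered ring to a dienylketene, and 6π-electrocyclisation with tautomerisation gives 5-[2-(4-benzyloxyphenyl)ethyl]-2,3-diisopropoxyphenol A1.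
- Merits: the substitution pattern is unambiguous and the B–C bridge arrives saturated, with no boron to remove. The three oxygens of ring C are fully differentiated, with the free phenol exactly where the diaryl ether must form and isopropyl ethers that come off under milder conditions than methyl ethers. In protecting-group logic and mildness of the end-game this road is better than the chosen one.
- Weak points: it builds a benzene ring whose pattern is already on sale in 1. Neither A2 nor A3 is an article of commerce and each needs several steps. After A1 both diaryl ethers, rings A and D and the macrocyclisation are still to come.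
- Comparison: the chosen plan reaches the same ring C oxidation pattern in three steps from 1 and unites all four rings in its key step. Neither plan is free of tin, since the chosen one uses 11, though only to make 12.

Alternative 2: The cut is the ring D carbon–oxygen bond of the C–O–D ether, made as the ring-closing bond. The seco phenol 2-fluoro-4-{2-[3-(4-{2-[3-hydroxy-4,5-dimethoxyphenyl]ethyl}phenoxy)-4,5-dimethoxyphenyl]ethyl}benzaldehyde A5 would be treated with a carbonate base in a dipolar aprotic solvent at high dilution. The ring C phenoxide displaces the fluoride ortho to the formyl group by addition–elimination and gives the formyl-substituted macrocycle A4. The formyl group is then removed by rhodium-mediated decarbonylation.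
- Merits: the ring closure is metal-free and gives the saturated macrocycle directly. Closures of this kind are likely to be at least as dependable as the reductive carbonyl coupling of the chosen plan, so in this respect the alternative is as good or better.
- Weak points: a formyl group is only a moderate activator, so the hindered phenoxide, flanked by a methoxy group, needs forcing temperatures with the aldehyde exposed to hot base. The activating group costs a decarbonylation step, the same price as the protodeboronation in the chosen plan. The main drawback is that A5 contains both bridges and the A–B ether, so three fragment unions must be run in line, with one phenol kept distinct from four methyl ethers throughout.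
- Comparison: against the safer ring closure the chosen plan sets a convergent union of two three-step halves made from one phenol.

Alternative 3: The cut is the ring A carbon–CH2 bond of the A–D bridge, traced back to an allyl aryl ether. The precursor A7 is a 19-membered macrocycle in which the middle oxygen of ring A carries a CH2–C(=CH2)–ring D unit. Heating A7 would move this unit by a [3,3] shift to a blocked ortho carbon and by a second [3,3] shift to the para carbon. The product is the carbon-linked macrocycle A6, with an exocyclic methylene on the bridge and a free middle phenol on ring A.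
- Merits: a carbon–carbon bond forms at an unfunctionalised ring carbon without any metal, and ring A needs no carbon substituent at the start.
- Weak points: A7 is itself a 19-membered ring that must first be closed, so the key step does not solve the macrocyclisation. Both shifts must pass through ordered six-membered arrays while the migrating unit stays tethered through rings D, C and B to the neighbouring oxygen. The ortho-dienone on the way carries a methoxy or aryloxy group at its quaternary carbon and can aromatise by losing it. The exocyclic methylene must then be excised by oxidative cleavage and carbonyl deoxygenation in the presence of electron-rich rings and a free phenol. The selectively freed phenol is of no use, because all four are freed at the end anyway.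
- Comparison: its one advantage, a ring A building block without a formyl group, is cancelled by the commercial availability of 1. The chosen plan is shorter and rests on precedented steps.

Key step: step 8

Assumption: the target has no stereocentre, so the boron-bearing carbon of 14 and the alkene geometry of 17 are left undefined in the structures, since steps 9 and 12 remove both.

## Route

Step 1
Reactants: 1 3-hydroxy-4,5-dimethoxybenzaldehyde; 2 (4-bromophenyl)boronic acid
Product: 3 3-(4-bromophenoxy)-4,5-dimethoxybenzaldehyde
Conditions: Cu(OAc)2, pyridine, 4 Å molecular sieves, CH2Cl2, air, rt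
Reagents that add atoms: none
Why: Chan–Lam oxidative C–O coupling of a phenol with an arylboronic acid proceeds at room temperature, where the aryl bromide and the aldehyde are inert; air returns the copper to the divalent state, so oxygen is the terminal oxidant.

Step 2
Reactants: 3 3-(4-bromophenoxy)-4,5-dimethoxybenzaldehyde
Product: 4 2-[3-(4-bromophenoxy)-4,5-dimethoxyphenyl]-1,3-dioxolane
Conditions: ethylene glycol, TsOH (cat.), toluene, reflux, Dean–Stark
Reagents that add atoms: ethylene glycol, OCCO
Why: Acid-catalysed acetalisation with azeotropic removal of water masks the aldehyde against the organolithium of step 8.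

Step 3
Reactants: 4 2-[3-(4-bromophenoxy)-4,5-dimethoxyphenyl]-1,3-dioxolane
Product: 5 2-{4-[5-(1,3-dioxolan-2-yl)-2,3-dimethoxyphenoxy]phenyl}-4,4,5,5-tetramethyl-1,3,2-dioxaborolane
Conditions: B2pin2, PdCl2(dppf) (cat.; dppf = 1,1'-bis(diphenylphosphino)ferrocene), KOAc, 1,4-dioxane, 85 °C
Reagents that add atoms: bis(pinacolato)diboron, CC1(C)OB(OC1(C)C)B1OC(C)(C)C(C)(C)O1
Why: Miyaura borylation of an unhindered aryl bromide; the weak acetate base leaves the dioxolane and the ethers untouched.

Step 4
Reactants: 1 3-hydroxy-4,5-dimethoxybenzaldehyde; 6 2-(3-bromophenyl)-1,3-dioxolane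
Product: 7 3-[3-(1,3-dioxolan-2-yl)phenoxy]-4,5-dimethoxybenzaldehyde
Conditions: CuI (cat.), picolinic acid (cat.), K3PO4, DMSO, 90 °C
Reagents that add atoms: none
Why: Ligand-accelerated Ullmann diaryl ether synthesis; the hindered partner is the phenoxide and the unhindered one the bromide, and the non-enolisable aldehyde and the acetal tolerate the phosphate base.

Step 5
Reactants: 7 3-[3-(1,3-dioxolan-2-yl)phenoxy]-4,5-dimethoxybenzaldehyde
Product: 9 3-[3-(1,3-dioxolan-2-yl)phenoxy]-4,5-dimethoxyphenol, via aryl formate 8 (not isolated)
Conditions: mCPBA, CH2Cl2, 0 °C → rt; then K2CO3 (cat.), MeOH, rt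
Reagents that add atoms: mCPBA, OOC(=O)c1cccc(Cl)c1
Why: Baeyer–Villiger (Dakin-type) oxidation; the aryl group, made electron-rich by the para methoxy group, migrates in preference to hydrogen to give formate 8, which methanolysis cleaves to the phenol. The only other aldehyde is masked, and the dioxolane should stand the weak carboxylic acid in CH2Cl2.

Step 6
Reactants: 9 3-[3-(1,3-dioxolan-2-yl)phenoxy]-4,5-dimethoxyphenol
Product: 10 3-[3-(1,3-dioxolan-2-yl)phenoxy]-4,5-dimethoxyphenyl trifluoromethanesulfonate
Conditions: PhNTf2, Et3N, DMAP (cat.), CH2Cl2, rt
Reagents that add atoms: N-phenylbis(trifluoromethanesulfonimide), O=S(=O)(N(c1ccccc1)S(=O)(=O)C(F)(F)F)C(F)(F)F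
Why: O-Sulfonylation of a phenol with a mild triflyl donor under basic conditions, which avoids the strong acid that triflic anhydride could release onto the acetal.

Step 7
Reactants: 11 tetravinyltin
Product: 12 vinyllithium
Conditions: n-BuLi, pentane, rt; precipitate collected under argon, washed, dissolved in Et2O
Reagents that add atoms: n-butyllithium, [Li]CCCC
Why: Tin–lithium exchange, driven by precipitation of vinyllithium from pentane, gives a halide-free reagent; halide would otherwise occupy the open site on palladium in step 8.

Step 8
Reactants: 5 2-{4-[5-(1,3-dioxolan-2-yl)-2,3-dimethoxyphenoxy]phenyl}-4,4,5,5-tetramethyl-1,3,2-dioxaborolane; 12 vinyllithium; 10 3-[3-(1,3-dioxolan-2-yl)phenoxy]-4,5-dimethoxyphenyl trifluoromethanesulfonate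
Product: 14 2-{1-{4-[5-(1,3-dioxolan-2-yl)-2,3-dimethoxyphenoxy]phenyl}-2-{3-[3-(1,3-dioxolan-2-yl)phenoxy]-4,5-dimethoxyphenyl}ethyl}-4,4,5,5-tetramethyl-1,3,2-dioxaborolane, via lithium vinylboronate complex 13 (not isolated)
Conditions: 5, 12, Et2O, 0 °C → rt; solvent exchange to THF; Pd(OAc)2 (cat.), MandyPhos-type ligand 1,1'-bis[bis(4-methoxy-3,5-dimethylphenyl)phosphino]-2,2'-bis[α-(dimethylamino)benzyl]ferrocene (cat., either enantiomer), 10, 60 °C
Reagents that add atoms: none
Why: Addition of 12 to the boron of 5 gives the tetracoordinate complex 13; zerovalent palladium formed from Pd(OAc)2 and the bisphosphine inserts into the C–OTf bond of 10, and because triflate does not bind, the cationic arylpalladium takes up the vinyl group of 13. This triggers a 1,2-shift of the ring B aryl group from boron to the adjacent carbon, anti to palladium, and reductive elimination then joins the terminal carbon to ring C and returns zerovalent palladium. The closest known reaction type is the palladium-catalysed conjunctive cross-coupling of vinylboronate complexes with aryl triflates, applied here to two larger aryl partners. No ring is closed. The one new stereocentre, the boron-bearing carbon, is set by the face of the vinyl group that the chiral ligand lets palladium bind, and either configuration serves because step 9 replaces boron by hydrogen. The step needs the 1,2-shift to outrun direct transfer of aryl or vinyl from boron to palladium (the Suzuki–Miyaura pathway), which the non-coordinating triflate, the halide-free 12 and the wide-bite-angle ligand secure. Carbon migrates in preference to the pinacol oxygen, the para aryloxy group makes ring B a good migrating group, the triflate carbon of 10 has no ortho substituent, and both dioxolanes are inert to 12.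

Step 9
Reactants: 14 2-{1-{4-[5-(1,3-dioxolan-2-yl)-2,3-dimethoxyphenoxy]phenyl}-2-{3-[3-(1,3-dioxolan-2-yl)phenoxy]-4,5-dimethoxyphenyl}ethyl}-4,4,5,5-tetramethyl-1,3,2-dioxaborolane
Product: 15 1-{4-[5-(1,3-dioxolan-2-yl)-2,3-dimethoxyphenoxy]phenyl}-2-{3-[3-(1,3-dioxolan-2-yl)phenoxy]-4,5-dimethoxyphenyl}ethane
Conditions: TBAF·3H2O, toluene, 80 °C
Reagents that add atoms: none
Why: Fluoride-promoted protodeboronation of a benzylic boronic ester: fluoride adds to boron and the benzylic C–B bond is protonated by the water of hydration. The basic medium leaves the acetals and ethers intact, and the stereocentre disappears.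

Step 10
Reactants: 15 1-{4-[5-(1,3-dioxolan-2-yl)-2,3-dimethoxyphenoxy]phenyl}-2-{3-[3-(1,3-dioxolan-2-yl)phenoxy]-4,5-dimethoxyphenyl}ethane
Product: 16 3-{4-[2-(3-(3-formylphenoxy)-4,5-dimethoxyphenyl)ethyl]phenoxy}-4,5-dimethoxybenzaldehyde
Conditions: 1 M HCl, THF, rt
Reagents that add atoms: water, O
Why: Acid-catalysed hydrolysis of both aryl dioxolanes; methyl and diaryl ethers are stable to dilute aqueous acid.

Step 11
Reactants: 16 3-{4-[2-(3-(3-formylphenoxy)-4,5-dimethoxyphenyl)ethyl]phenoxy}-4,5-dimethoxybenzaldehyde
Product: 17 macrocyclic stilbene: the 19-membered tetramethyl ether with a CH=CH bridge between rings A and D (E or Z, or both)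
Conditions: TiCl4, Zn, THF, reflux; slow addition of 16 (syringe pump, high dilution)
Reagents that add atoms: none
Why: Intramolecular McMurry coupling: low-valent titanium made from TiCl4 and Zn couples the two aryl aldehydes through a titanium pinacolate and deoxygenates it to the alkene. Slow addition favours ring closure over oligomerisation, and the ethers are inert.

Step 12
Reactants: 17 macrocyclic stilbene
Product: 18 macrocyclic tetramethyl ether of the target (CH2CH2 bridge between rings A and D)
Conditions: H2 (1 atm), Pd/C, EtOAc, rt
Reagents that add atoms: none
Why: Heterogeneous hydrogenation of a stilbene double bond; both alkene isomers converge on one product, and diaryl ethers are not hydrogenolysed under these conditions.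

Step 13
Reactants: 18 macrocyclic tetramethyl ether of the target
Product: 19 CNP0511668.0, the 19-membered macrocycle with free catechols on rings A and C
Conditions: BBr3, CH2Cl2, −78 °C → rt; then H2O, 0 °C
Reagents that add atoms: none
Why: Lewis-acid cleavage of the four aryl methyl ethers by bromide attack at methyl of the boron-complexed ethers. Diaryl ethers lack an alkyl carbon open to attack and survive, and the air-sensitive polyphenol is freed only in this last step.

## Compound list

1 | 3-hydroxy-4,5-dimethoxybenzaldehyde | O=Cc1cc(O)c(OC)c(OC)c1 | starting material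
2 | (4-bromophenyl)boronic acid | OB(O)c1ccc(Br)cc1 | starting material
3 | 3-(4-bromophenoxy)-4,5-dimethoxybenzaldehyde | O=Cc1cc(OC)c(OC)c(c1)Oc1ccc(Br)cc1 | intermediate
4 | 2-[3-(4-bromophenoxy)-4,5-dimethoxyphenyl]-1,3-dioxolane | COc1cc(cc(c1OC)Oc1ccc(Br)cc1)C1OCCO1 | intermediate
5 | 2-{4-[5-(1,3-dioxolan-2-yl)-2,3-dimethoxyphenoxy]phenyl}-4,4,5,5-tetramethyl-1,3,2-dioxaborolane | COc1cc(cc(c1OC)Oc1ccc(cc1)B1OC(C)(C)C(C)(C)O1)C1OCCO1 | intermediate
6 | 2-(3-bromophenyl)-1,3-dioxolane | Brc1cccc(c1)C1OCCO1 | starting material
7 | 3-[3-(1,3-dioxolan-2-yl)phenoxy]-4,5-dimethoxybenzaldehyde | COc1cc(C=O)cc(c1OC)Oc1cccc(c1)C1OCCO1 | intermediate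
8 | 3-[3-(1,3-dioxolan-2-yl)phenoxy]-4,5-dimethoxyphenyl formate | COc1cc(OC=O)cc(c1OC)Oc1cccc(c1)C1OCCO1 | intermediate
9 | 3-[3-(1,3-dioxolan-2-yl)phenoxy]-4,5-dimethoxyphenol | COc1cc(O)cc(c1OC)Oc1cccc(c1)C1OCCO1 | intermediate
10 | 3-[3-(1,3-dioxolan-2-yl)phenoxy]-4,5-dimethoxyphenyl trifluoromethanesulfonate | COc1cc(OS(=O)(=O)C(F)(F)F)cc(c1OC)Oc1cccc(c1)C1OCCO1 | intermediate
11 | tetravinyltin (tetraethenylstannane) | C=C[Sn](C=C)(C=C)C=C | starting material
12 | vinyllithium | [Li]C=C | intermediate
13 | lithium vinylboronate complex of 5 (boron carrying vinyl, the ring B aryl group and pinacolate) | [Li+].C=C[B-]1(OC(C)(C)C(C)(C)O1)c1ccc(cc1)Oc1cc(cc(OC)c1OC)C1OCCO1 | intermediate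
14 | 2-{1-{4-[5-(1,3-dioxolan-2-yl)-2,3-dimethoxyphenoxy]phenyl}-2-{3-[3-(1,3-dioxolan-2-yl)phenoxy]-4,5-dimethoxyphenyl}ethyl}-4,4,5,5-tetramethyl-1,3,2-dioxaborolane (either configuration at the boron-bearing carbon) | COc1cc(cc(c1OC)Oc1ccc(cc1)C(B1OC(C)(C)C(C)(C)O1)Cc1cc(OC)c(OC)c(c1)Oc1cccc(c1)C1OCCO1)C1OCCO1 | intermediate
15 | 1-{4-[5-(1,3-dioxolan-2-yl)-2,3-dimethoxyphenoxy]phenyl}-2-{3-[3-(1,3-dioxolan-2-yl)phenoxy]-4,5-dimethoxyphenyl}ethane | COc1cc(cc(c1OC)Oc1ccc(cc1)CCc1cc(OC)c(OC)c(c1)Oc1cccc(c1)C1OCCO1)C1OCCO1 | intermediate
16 | 3-{4-[2-(3-(3-formylphenoxy)-4,5-dimethoxyphenyl)ethyl]phenoxy}-4,5-dimethoxybenzaldehyde | COc1cc(C=O)cc(c1OC)Oc1ccc(cc1)CCc1cc(OC)c(OC)c(c1)Oc1cccc(C=O)c1 | intermediate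
17 | macrocyclic stilbene, 19-membered tetramethyl ether with CH=CH between rings A and D (E or Z) | COc1cc2cc(c1OC)Oc1ccc(cc1)CCc1cc(OC)c(OC)c(c1)Oc1cccc(c1)C=C2 | intermediate
18 | macrocyclic tetramethyl ether of the target | COc1cc2cc(c1OC)Oc1ccc(cc1)CCc1cc(OC)c(OC)c(c1)Oc1cccc(c1)CC2 | intermediate
19 | CNP0511668.0, 19-membered macrocycle with free catechols on rings A and C | Oc1cc2cc(c1O)Oc1ccc(cc1)CCc1cc(O)c(O)c(c1)Oc1cccc(c1)CC2 | target

## Step count and risks

Total step count: 13. Longest linear sequence: 9 steps (steps 1–3 and 8–13; the branch through steps 4–6 and 8–13 is equally long). Step 7 is a one-step side branch.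

**Step 8 (key step).**
- Risk: direct transfer of the aryl or vinyl group from boron to palladium may compete with alkene binding and the 1,2-shift. Oxidative addition into the electron-rich triflate may also be slow enough for the boronate complex to revert or decompose.
- Fallback: the same two bonds would be made one after the other, from 4 to 15.
  - Suzuki–Miyaura vinylation of 4 (potassium vinyltrifluoroborate, PdCl2(dppf), K2CO3, THF/H2O, 70 °C) would give the styrene 2-[3-(4-ethenylphenoxy)-4,5-dimethoxyphenyl]-1,3-dioxolane F1.
  - Anti-Markovnikov hydroboration with 9-BBN in THF would give the alkylborane 9-{2-[4-(5-(1,3-dioxolan-2-yl)-2,3-dimethoxyphenoxy)phenyl]ethyl}-9-borabicyclo[3.3.1]nonane F2.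
  - F2 would be coupled without isolation with 10 (PdCl2(dppf), K3PO4, THF/DMF/H2O, 60 °C) in a B-alkyl Suzuki–Miyaura reaction to give 15.
  - The route is rejoined at 15, and step 9 is not needed.

**Step 9.**
- Risk: heterolysis of the carbon–boron bond may be slow at a secondary benzylic carbon whose aryl group carries an electron-donating para oxygen. Prolonged heating then invites air oxidation of the boronate.
- Fallback: the boron would be exchanged for oxygen and the oxygen removed by a radical route, from 14 to 15.
  - Oxidation of 14 (NaBO3·4H2O, THF/H2O, rt) would give the alcohol 1-{4-[5-(1,3-dioxolan-2-yl)-2,3-dimethoxyphenoxy]phenyl}-2-{3-[3-(1,3-dioxolan-2-yl)phenoxy]-4,5-dimethoxyphenyl}ethan-1-ol F3.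
  - Acylation with 1,1'-thiocarbonyldiimidazole (DMAP, CH2Cl2) would give its O-(imidazol-1-ylthiocarbonyl) derivative F4.
  - Barton–McCombie deoxygenation (Bu3SnH, AIBN, toluene, 90 °C) would then give 15, where the route is rejoined.

**Step 11.**
- Risk: intermolecular carbonyl coupling to oligomers, or arrest at the titanium pinacolate stage, may take over if the two aldehydes cannot easily reach each other across the open chain.
- Fallback: the ring would be closed by metathesis, from 16 to 17.
  - Double Wittig methylenation of 16 (Ph3PCH3Br, KOt-Bu, THF, 0 °C) would give the bis-styrene 1-ethenyl-3-{4-[2-(3-(3-ethenylphenoxy)-4,5-dimethoxyphenyl)ethyl]phenoxy}-4,5-dimethoxybenzene F5.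
  - Ring-closing metathesis (second-generation Grubbs catalyst, RuCl2(=CHPh)(PCy3)(H2IMes), CH2Cl2, 40 °C, high dilution) would give 17 with loss of ethene, and the route is rejoined there.

**Step 4.**
- Risk: C–O coupling of a phenoxide flanked by a methoxy group and deactivated by the formyl group may be slow. Reduction of the aryl bromide or base-induced degradation of the aldehyde could then overtake it at 90 °C.
- Fallback: the polarity of the ether formation would be reversed, from 6 to 7.
  - Bromine–lithium exchange on 6 (n-BuLi, THF, −78 °C), trapping with B(Oi-Pr)3 and a near-neutral aqueous work-up would give [3-(1,3-dioxolan-2-yl)phenyl]boronic acid F6.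
  - Chan–Lam coupling of F6 with 1 (Cu(OAc)2, pyridine, 4 Å molecular sieves, CH2Cl2, air, rt) would give 7, where the route is rejoined.

## Further compounds

F1 | step 8 | 2-[3-(4-ethenylphenoxy)-4,5-dimethoxyphenyl]-1,3-dioxolane | COc1cc(cc(c1OC)Oc1ccc(C=C)cc1)C1OCCO1
F2 | step 8 | 9-{2-[4-(5-(1,3-dioxolan-2-yl)-2,3-dimethoxyphenoxy)phenyl]ethyl}-9-borabicyclo[3.3.1]nonane | COc1cc(cc(c1OC)Oc1ccc(CCB2C3CCCC2CCC3)cc1)C1OCCO1
F3 | step 9 | 1-{4-[5-(1,3-dioxolan-2-yl)-2,3-dimethoxyphenoxy]phenyl}-2-{3-[3-(1,3-dioxolan-2-yl)phenoxy]-4,5-dimethoxyphenyl}ethan-1-ol | COc1cc(cc(c1OC)Oc1ccc(cc1)C(O)Cc1cc(OC)c(OC)c(c1)Oc1cccc(c1)C1OCCO1)C1OCCO1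
F4 | step 9 | O-(imidazol-1-ylthiocarbonyl) derivative of F3 (O-alkyl 1H-imidazole-1-carbothioate) | COc1cc(cc(c1OC)Oc1ccc(cc1)C(OC(=S)n1ccnc1)Cc1cc(OC)c(OC)c(c1)Oc1cccc(c1)C1OCCO1)C1OCCO1
F5 | step 11 | 1-ethenyl-3-{4-[2-(3-(3-ethenylphenoxy)-4,5-dimethoxyphenyl)ethyl]phenoxy}-4,5-dimethoxybenzene | COc1cc(C=C)cc(c1OC)Oc1ccc(cc1)CCc1cc(OC)c(OC)c(c1)Oc1cccc(C=C)c1
F6 | step 4 | [3-(1,3-dioxolan-2-yl)phenyl]boronic acid | OB(O)c1cccc(c1)C1OCCO1
A1 | alternative 1 | 5-[2-(4-benzyloxyphenyl)ethyl]-2,3-diisopropoxyphenol | CC(C)Oc1c(O)cc(CCc2ccc(OCc3ccccc3)cc2)cc1OC(C)C
A2 | alternative 1 | 4-chloro-2,3-diisopropoxycyclobut-2-en-1-one | O=C1C(Cl)C(OC(C)C)=C1OC(C)C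
A3 | alternative 1 | tributyl[4-(4-benzyloxyphenyl)but-1-en-2-yl]stannane | C=C(CCc1ccc(OCc2ccccc2)cc1)[Sn](CCCC)(CCCC)CCCC
A4 | alternative 2 | 19-membered macrocyclic tetramethyl ether with a formyl group on ring D ortho to the ring C–O–ring D oxygen | COc1cc2cc(c1OC)Oc1ccc(cc1)CCc1cc(OC)c(OC)c(c1)Oc1cc(CC2)ccc1C=O
A5 | alternative 2 | 2-fluoro-4-{2-[3-(4-{2-[3-hydroxy-4,5-dimethoxyphenyl]ethyl}phenoxy)-4,5-dimethoxyphenyl]ethyl}benzaldehyde | COc1cc(CCc2ccc(C=O)c(F)c2)cc(c1OC)Oc1ccc(cc1)CCc1cc(OC)c(OC)c(O)c1
A6 | alternative 3 | carbon-linked 19-membered macrocycle with an exocyclic methylene on the A–D bridge carbon next to ring D and a free middle phenol on ring A | COc1cc2cc(c1O)Oc1ccc(cc1)CCc1cc(OC)c(OC)c(c1)Oc1cccc(c1)C(=C)C2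
A7 | alternative 3 | 19-membered macrocyclic 2-arylallyl aryl ether in which the middle oxygen of ring A carries CH2–C(=CH2)–ring D | COc1cccc2c1OCC(=C)c1cccc(c1)Oc1cc(CCc3ccc(O2)cc3)cc(OC)c1OC
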